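**Retrosynthetic overview**
- The target is an open-chain, achiral bis(bibenzyl): ring A (3-hydroxyphenyl)–CH2CH2–ring B (para-phenylene)–O–ring C (2-aryloxyphenol)–CH2CH2–ring D (catechol). All four arenes are bought, so no ring is formed.
- The strategy rests on the ring A–CH2–CH2–ring B bridge, two unsubstituted sp3 carbons between two arene carbons. It is traced back to a C≡C unit from ethynyltrimethylsilane, stitched in one flask between 3-iodoanisole and a ring B aryl iodide, then hydrogenated.
- The ring B–O–ring C ether comes from copper-catalysed mono-arylation of the ring C phenol with 1,4-diiodobenzene; the iodine that is left is the handle for the alkyne coupling.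
- The ring C–CH2CH2–ring D bridge comes from Wittig olefination of O-benzylisovanillin with a 2,3-dimethoxybenzyl ylide, then one hydrogenation that saturates the alkene and frees the phenol.
- Order of assembly: D–C bridge, ring B onto ring C, ring A through the alkyne, reduction, fourfold O-demethylation.

Key step: step 5

Assumption: the isovanillin hydroxyl is brought in as its purchasable benzyl ether, so the Wittig step meets no phenoxide and the benzyl group is lost in the hydrogenation that follows; the target has no stereocentre, so none has to be set.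

**Step 1**
Reactants: 1 (2,3-dimethoxyphenyl)methanol
Product: 2 (2,3-dimethoxybenzyl)triphenylphosphonium bromide
Conditions: PPh3·HBr (1.05 equiv), MeCN, reflux
Reagents that add atoms: triphenylphosphine hydrobromide, [Br-].c1ccc([PH+](c2ccccc2)c2ccccc2)cc1
Why: HBr ionises the electron-rich benzylic alcohol and triphenylphosphine captures the benzylic electrophile, the usual direct phosphonium salt formation from a benzylic alcohol (SN1-type substitution).

**Step 2**
Reactants: 2 (2,3-dimethoxybenzyl)triphenylphosphonium bromide; 3 3-(benzyloxy)-4-methoxybenzaldehyde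
Product: 5 1-[2-(3-benzyloxy-4-methoxyphenyl)ethenyl]-2,3-dimethoxybenzene (E/Z mixture), via (2,3-dimethoxybenzylidene)triphenylphosphorane 4 (not isolated)
Conditions: KOtBu (1.1 equiv), THF, 0 °C; then 3, 0 °C to rt
Reagents that add atoms: none
Why: Wittig olefination of a non-enolisable aryl aldehyde by a semi-stabilised benzylic ylide; the expected E/Z mixture is of no consequence because step 3 saturates the double bond.

**Step 3**
Reactants: 5 1-[2-(3-benzyloxy-4-methoxyphenyl)ethenyl]-2,3-dimethoxybenzene
Product: 6 5-[2-(2,3-dimethoxyphenyl)ethyl]-2-methoxyphenol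
Conditions: H2 (1 atm), 10% Pd/C, EtOAc/EtOH, rt
Reagents that add atoms: none
Why: Heterogeneous catalytic hydrogenation saturates the stilbene and hydrogenolyses the benzyl aryl ether in the same operation, while the methyl ethers are inert.

**Step 4**
Reactants: 6 5-[2-(2,3-dimethoxyphenyl)ethyl]-2-methoxyphenol; 7 1,4-diiodobenzene
Product: 8 1-[2-[3-(4-iodophenoxy)-4-methoxyphenyl]ethyl]-2,3-dimethoxybenzene
Conditions: 7 (4 equiv), CuI (10 mol%), picolinic acid (20 mol%), K3PO4 (2 equiv), DMSO, 85 °C
Reagents that add atoms: none
Why: Ullmann-type diaryl ether synthesis with picolinic acid-ligated monovalent copper, which accepts ortho-substituted phenols; the excess of the symmetrical diiodide and the lower reactivity of the electron-rich product iodide should hold the reaction at one arylation.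

**Step 5**
Reactants: 9 3-iodoanisole; 10 ethynyltrimethylsilane; 8 1-[2-[3-(4-iodophenoxy)-4-methoxyphenyl]ethyl]-2,3-dimethoxybenzene
Product: 13 1-[2-[3-[4-[(3-methoxyphenyl)ethynyl]phenoxy]-4-methoxyphenyl]ethyl]-2,3-dimethoxybenzene, via [(3-methoxyphenyl)ethynyl]trimethylsilane 11 (not isolated), via 1-ethynyl-3-methoxybenzene 12 (not isolated)
Conditions: 9 (1.30 equiv), 10 (1.25 equiv), PdCl2(PPh3)2 (6 mol%), CuI (10 mol%), Et3N (6 equiv), degassed toluene, rt; then 8 (1.00 equiv), DBU (12 equiv), H2O (0.5 equiv relative to 11), rt to 60 °C
Reagents that add atoms: none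
Why: PdCl2(PPh3)2 is reduced in the flask to zerovalent palladium, which adds oxidatively to the C–I bond of 9; the copper acetylide formed from 10 with CuI and Et3N transmetalates to divalent palladium, and reductive elimination gives silylalkyne 11 (Sonogashira coupling). Only after 9 is used up are 8, DBU and water added: attack at silicon frees the terminal alkyne 12, which enters a second Sonogashira cycle with 8 to give 13, the closest known reaction type being the one-flask Sonogashira coupling, in situ desilylation and second Sonogashira coupling that gives unsymmetrical diarylalkynes. No ring is closed and no stereocentre is formed; the step makes the ring A–C(sp) and ring B–C(sp) bonds. The selectivity needed is the unsymmetrical diarylalkyne over the two symmetrical diarylalkynes and over the oxidatively coupled diyne; it is secured by the trimethylsilyl group, which blocks the second alkyne terminus until the second iodide is present, by the gradual release of 12 under DBU and a substoichiometric amount of water, and by exclusion of oxygen. A slight excess of 9 over 10 leaves no free ethynylsilane to bridge two molecules of 8, and 11 is used in excess over 8 so that the more valuable iodide is consumed. Iodide 8, though electron-rich, should still undergo oxidative addition at or slightly above room temperature.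

**Step 6**
Reactants: 13 1-[2-[3-[4-[(3-methoxyphenyl)ethynyl]phenoxy]-4-methoxyphenyl]ethyl]-2,3-dimethoxybenzene
Product: 14 1-[2-[3-[4-[2-(3-methoxyphenyl)ethyl]phenoxy]-4-methoxyphenyl]ethyl]-2,3-dimethoxybenzene
Conditions: H2 (1 atm), 10% Pd/C, EtOAc/MeOH, rt
Reagents that add atoms: none
Why: Catalytic hydrogenation of the internal diarylalkyne over Pd/C runs through the stilbene to the CH2CH2 bridge, and the methyl and diaryl ethers are untouched.

**Step 7**
Reactants: 14 1-[2-[3-[4-[2-(3-methoxyphenyl)ethyl]phenoxy]-4-methoxyphenyl]ethyl]-2,3-dimethoxybenzene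
Product: 15 3-[2-[4-hydroxy-3-[4-[2-(3-hydroxyphenyl)ethyl]phenoxy]phenyl]ethyl]benzene-1,2-diol
Conditions: BBr3 (8 equiv), CH2Cl2, −78 °C to rt; then H2O, 0 °C
Reagents that add atoms: none
Why: Lewis acid-mediated aryl methyl ether cleavage, in which BBr3 complexes each methoxy oxygen and bromide attacks the methyl group (SN2); the diaryl ether oxygen carries only sp2 carbons and cannot be cleaved this way, and hydrolysis of the aryl borates frees the four phenols.

**Compound list**
1 | (2,3-dimethoxyphenyl)methanol | COc1cccc(CO)c1OC | starting material
2 | (2,3-dimethoxybenzyl)triphenylphosphonium bromide | COc1cccc(C[P+](c2ccccc2)(c2ccccc2)c2ccccc2)c1OC.[Br-] | intermediate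
3 | 3-(benzyloxy)-4-methoxybenzaldehyde (O-benzylisovanillin) | COc1ccc(C=O)cc1OCc1ccccc1 | starting material
4 | (2,3-dimethoxybenzylidene)triphenylphosphorane | COc1cccc(C=P(c2ccccc2)(c2ccccc2)c2ccccc2)c1OC | intermediate (not isolated)
5 | 1-[2-(3-benzyloxy-4-methoxyphenyl)ethenyl]-2,3-dimethoxybenzene, E/Z mixture | COc1cccc(C=Cc2ccc(OC)c(OCc3ccccc3)c2)c1OC | intermediate
6 | 5-[2-(2,3-dimethoxyphenyl)ethyl]-2-methoxyphenol | COc1cccc(CCc2ccc(OC)c(O)c2)c1OC | intermediate
7 | 1,4-diiodobenzene | Ic1ccc(I)cc1 | starting material
8 | 1-[2-[3-(4-iodophenoxy)-4-methoxyphenyl]ethyl]-2,3-dimethoxybenzene (ring B iodide) | COc1cccc(CCc2ccc(OC)c(Oc3ccc(I)cc3)c2)c1OC | intermediate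
9 | 3-iodoanisole | COc1cccc(I)c1 | starting material
10 | ethynyltrimethylsilane | C#C[Si](C)(C)C | starting material
11 | [(3-methoxyphenyl)ethynyl]trimethylsilane | COc1cccc(C#C[Si](C)(C)C)c1 | intermediate (not isolated)
12 | 1-ethynyl-3-methoxybenzene | COc1cccc(C#C)c1 | intermediate (not isolated)
13 | 1-[2-[3-[4-[(3-methoxyphenyl)ethynyl]phenoxy]-4-methoxyphenyl]ethyl]-2,3-dimethoxybenzene | COc1cccc(C#Cc2ccc(Oc3cc(CCc4cccc(OC)c4OC)ccc3OC)cc2)c1 | intermediate
14 | 1-[2-[3-[4-[2-(3-methoxyphenyl)ethyl]phenoxy]-4-methoxyphenyl]ethyl]-2,3-dimethoxybenzene | COc1cccc(CCc2ccc(Oc3cc(CCc4cccc(OC)c4OC)ccc3OC)cc2)c1 | intermediate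
15 | 3-[2-[4-hydroxy-3-[4-[2-(3-hydroxyphenyl)ethyl]phenoxy]phenyl]ethyl]benzene-1,2-diol | Oc1cccc(CCc2ccc(Oc3cc(CCc4cccc(O)c4O)ccc3O)cc2)c1 | target

**Step count**
Total steps: 7. Longest linear sequence: 7 steps (1 → 2 → 5 → 6 → 8 → 13 → 14 → 15).

**Steps most likely to fail**

Step 5. The silyl group may be lost while 3-iodoanisole is still present, which would give the symmetrical diarylalkyne. The freed alkyne may dimerise oxidatively on copper if oxygen enters. Oxidative addition to the electron-rich iodide may be slow, so the alkyne is consumed by side reactions first. The fallback sets out from iodide 8 and gives up the alkyne linchpin for an alkene. A Mizoroki–Heck reaction of 8 with 3-methoxystyrene (Pd(OAc)2, P(o-tol)3, Et3N, DMF, 100 °C) should give (E)-1-[2-[3-[4-[2-(3-methoxyphenyl)ethenyl]phenoxy]-4-methoxyphenyl]ethyl]-2,3-dimethoxybenzene F1. Hydrogenation of this stilbene (H2, Pd/C, EtOAc) comes back to the route at 14.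

Step 4. The remaining iodine of the product may be arylated a second time, coupling of the ortho-methoxy phenol may be sluggish, and separation from the large excess of diiodide may be tedious. The fallback sets out from phenol 6 and makes the two ends of ring B chemically different: a Chan–Lam coupling with 4-iodophenylboronic acid (Cu(OAc)2, pyridine, 4 Å molecular sieves, CH2Cl2, air, rt). Under oxidative divalent-copper conditions only the boron-bearing carbon reacts and the aryl iodide is inert at room temperature. It comes back to the route at iodide 8 itself, so the detour holds no new compound (F0).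

Step 7. Cleavage of the four ethers may stop at partly methylated phenols, and the free catechol may oxidise during isolation. The fallback sets out from 14 and changes both the mode of cleavage and the way the product is isolated. A pyridinium chloride melt (190 °C, argon) protonates each ether oxygen and chloride removes the methyl group. The crude tetraphenol is acetylated at once (Ac2O, pyridine) to the tetraacetate 3-[2-[4-acetoxy-3-[4-[2-(3-acetoxyphenyl)ethyl]phenoxy]phenyl]ethyl]-1,2-phenylene diacetate F2, which is stable to air and chromatography. Acid methanolysis (HCl in MeOH, rt, degassed) then comes back to the route at 15.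

**Further compounds**
F1 | step 5 | (E)-1-[2-[3-[4-[2-(3-methoxyphenyl)ethenyl]phenoxy]-4-methoxyphenyl]ethyl]-2,3-dimethoxybenzene | COc1cccc(/C=C/c2ccc(Oc3cc(CCc4cccc(OC)c4OC)ccc3OC)cc2)c1
F0 | step 4 | none | none
F2 | step 7 | 3-[2-[4-acetoxy-3-[4-[2-(3-acetoxyphenyl)ethyl]phenoxy]phenyl]ethyl]-1,2-phenylene diacetate | CC(=O)Oc1cccc(CCc2ccc(Oc3cc(CCc4cccc(OC(C)=O)c4OC(C)=O)ccc3OC(C)=O)cc2)c1
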